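Locants: side chain O–C1–C2–C3–C4(C15H3); ring A = cyclohexene C5–C10 with C5=C10 and C14H2–O on C10; ring B = lactone O–C8–C7–C11–C12(=O); C13 = methylidene carbon on C11.
Retrosynthesis: the methacrylate, both acetates and C13 are removed first; the tetrasubstituted C5=C10 bond of ring A is then cut by ring-closing metathesis, leaving a trans-4,5-disubstituted γ-butyrolactone (ring B) with a methylidene group on each arm.
Feature that permits this cut: C5 and C10 each carry exactly one carbon outside ring A (C4 and C14), so both halves can be terminal 1,1-disubstituted alkenes, and ring B, trans-fused across C7–C8, together with the C6 hydroxyl holds the two arms side by side.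
Further cuts: the lactone C12–O8 bond, C8–C9 (Weinreb amide plus a 2-(PMB-oxymethyl)allyl Grignard reagent) and C6–C7 (anti aldol), giving a succinate imide, an allyl chloride from 2-methylidenepropane-1,3-diol and an α-methylidene aldehyde from (S)-citronellal.
Forward order: C6–C7 and then C8–C9 are joined, ring B is closed by lactonisation, ring A by metathesis, and C13 and the three esters are added last.
Stereochemistry: C4 comes from (S)-citronellal, C6 and C7 from the (S)-benzyl-oxazolidinone in a MgCl2-catalysed anti aldol, C8 from a hydroxyl-directed 1,3-anti reduction; the metathesis creates no stereocentre.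
Key step: step 14

Remarks
- Abbreviations: TBS = tert-butyldimethylsilyl, TES = triethylsilyl, PMB = 4-methoxybenzyl, PPTS = pyridinium p-toluenesulfonate, CSA = camphor-10-sulfonic acid. Acyclic precursors keep the ring locants; descriptors such as (4S,6S,7R) refer to these locants.
- Assumption: the MgCl2-catalysed aldol is taken to follow the usual sense for N-acyl oxazolidinones (the aldehyde adds to the chelated Z-enolate on the face away from the benzyl group, anti relationship); the (S)-auxiliary is chosen on that basis.

Step 1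
Reactants: 1 (S)-citronellal
Product: 2 (6S)-8,8-dimethoxy-2,6-dimethyloct-2-ene
Conditions: HC(OMe)3, PPTS (5 mol%), MeOH, 0 → 23 °C
Reagents that add atoms: trimethyl orthoformate, COC(OC)OC; methanol, CO
Why: Acid-catalysed acetalisation with the orthoformate as water scavenger masks the aldehyde for the oxidative cleavage, the weak pyridinium acid being too mild to start the carbonyl-ene cyclisation of citronellal, and the future C4 centre is not touched.

Step 2
Reactants: 2 (6S)-8,8-dimethoxy-2,6-dimethyloct-2-ene
Product: 4 (4S)-6,6-dimethoxy-4-methylhexan-1-ol, via ozonide 3 (not isolated)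
Conditions: O3, CH2Cl2, −78 °C, to the first blue tinge; then NaBH4, MeOH, −78 → 23 °C
Reagents that add atoms: ozone, [O-][O+]=O
Why: Ozonolysis of the electron-rich trisubstituted alkene with reductive borohydride work-up cuts off the isopropylidene end and leaves the primary alcohol that becomes C1–O, the acyclic acetal being stable to ozone at −78 °C when no excess is passed.

Step 3
Reactants: 4 (4S)-6,6-dimethoxy-4-methylhexan-1-ol
Product: 5 tert-butyl{[(4S)-6,6-dimethoxy-4-methylhexyl]oxy}dimethylsilane
Conditions: TBSCl, imidazole, CH2Cl2, 23 °C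
Reagents that add atoms: tert-butyldimethylsilyl chloride, CC(C)(C)[Si](C)(C)Cl
Why: Silyl ether formation on an unhindered primary alcohol gives a group that should survive amines, organomagnesium reagents and hydrides until the late fluoride step.

Step 4
Reactants: 5 tert-butyl{[(4S)-6,6-dimethoxy-4-methylhexyl]oxy}dimethylsilane
Product: 6 (3S)-6-[(tert-butyldimethylsilyl)oxy]-3-methylhexanal
Conditions: SiO2, 10% aq oxalic acid, CH2Cl2, 23 °C
Reagents that add atoms: water, O
Why: Mild heterogeneous acetal hydrolysis, in which the acyclic dimethyl acetal of an aliphatic aldehyde is cleaved much faster than a primary TBS ether.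

Step 5
Reactants: 6 (3S)-6-[(tert-butyldimethylsilyl)oxy]-3-methylhexanal
Product: 7 (3S)-6-[(tert-butyldimethylsilyl)oxy]-3-methyl-2-methylidenehexanal
Conditions: aq HCHO (37%), pyrrolidine (10 mol%), EtCO2H (10 mol%), i-PrOH, 45 °C
Reagents that add atoms: formaldehyde, C=O
Why: Amine-catalysed α-methylenation (Mannich condensation through the enamine of 6 and loss of the amine) installs the C5 methylidene, and the neighbouring stereocentre, β to the carbonyl in 6 and outside any enolisable system in 7, should keep its configuration.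

Step 6
Reactants: 8 4-tert-butoxy-4-oxobutanoic acid; 9 (4S)-4-benzyl-1,3-oxazolidin-2-one
Product: 11 tert-butyl 4-[(4S)-4-benzyl-2-oxo-1,3-oxazolidin-3-yl]-4-oxobutanoate, via mixed pivalic anhydride 10 (not isolated)
Conditions: PivCl, Et3N, THF, −20 °C; then LiCl, 9, −20 → 23 °C
Reagents that add atoms: none
Why: N-acylation of the oxazolidinone through the mixed anhydride under LiCl/Et3N activation, in which the oxazolidinone nitrogen attacks the unhindered succinyl carbonyl and no strong base comes near the tert-butyl ester.

Step 7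
Reactants: 12 2-methylidenepropane-1,3-diol
Product: 13 2-{[(4-methoxybenzyl)oxy]methyl}prop-2-en-1-ol
Conditions: NaH (1.0 equiv), THF/DMF, 0 °C; PMBCl (1.0 equiv), n-Bu4NI (5 mol%), 0 → 23 °C; diol in two-fold excess
Reagents that add atoms: 4-methoxybenzyl chloride, COc1ccc(CCl)cc1
Why: Williamson etherification of the mono-alkoxide of a symmetric diol, where the excess of diol should hold bis-alkylation down and the unchanged diol is removed with water.

Step 8
Reactants: 13 2-{[(4-methoxybenzyl)oxy]methyl}prop-2-en-1-ol
Product: 15 1-({[2-(chloromethyl)prop-2-en-1-yl]oxy}methyl)-4-methoxybenzene, via allylic mesylate 14 (not isolated)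
Conditions: MsCl, Et3N, CH2Cl2, −10 °C; then LiCl, DMF, 23 °C
Reagents that add atoms: lithium chloride, [Li+].[Cl-]
Why: Sulfonylation followed by chloride displacement at the primary allylic carbon, direct and allylic (SN2′) substitution leading to the same chloride because the two CH2 termini of the allyl unit become equivalent.

Step 9
Reactants: 11 tert-butyl 4-[(4S)-4-benzyl-2-oxo-1,3-oxazolidin-3-yl]-4-oxobutanoate; 7 (3S)-6-[(tert-butyldimethylsilyl)oxy]-3-methyl-2-methylidenehexanal
Product: 17 anti-aldol adduct (4S,6S,7R) with 6-OH and the imide at C8, via trimethylsilyl ether 16 (not isolated)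
Conditions: MgCl2 (20 mol%), Et3N, Me3SiCl, EtOAc, 23 °C; then PPTS, MeOH, 0 °C
Reagents that add atoms: none
Why: Magnesium-halide-catalysed direct anti aldol reaction of an N-acyl oxazolidinone with a non-enolisable enal (soft enolisation of the imide, O-silylation of the aldolate for turnover), in which the chelated Z-enolate is expected to add through a boat-like transition state on the face away from the benzyl group, setting C7 (R) and C6 (S) anti to each other, with the C4 centre a spectator and the tert-butyl ester too hindered to lactonise with the new hydroxyl.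

Step 10
Reactants: 17 anti-aldol adduct (4S,6S,7R)
Product: 18 Weinreb amide (4S,6S,7R) with C8(=O)N(OMe)Me in place of the imide
Conditions: MeNH(OMe)·HCl, AlMe3, CH2Cl2, −20 → 0 °C
Reagents that add atoms: N,O-dimethylhydroxylamine hydrochloride, CNOC.Cl
Why: Aluminium-amide transamination (Weinreb amidation) of a β-hydroxy imide, in which the aluminium alkoxide at O6 directs the amide to the exocyclic C8 carbonyl and releases the auxiliary while the tert-butyl ester, the silyl ether and all stereocentres stay as they are.

Step 11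
Reactants: 18 Weinreb amide (4S,6S,7R); 15 1-({[2-(chloromethyl)prop-2-en-1-yl]oxy}methyl)-4-methoxybenzene
Product: 20 β-hydroxy ketone (4S,6S,7R) with C8=O bonded to C9H2–C10(=CH2)–C14H2–OPMB, via allylmagnesium chloride 19 (not isolated)
Conditions: 15, Mg, THF, 0 °C; then 18, THF, −78 → −40 °C (3 equiv of 19); AcOH, THF, −78 °C, then aq NH4Cl
Reagents that add atoms: none
Why: Weinreb ketone synthesis, in which the first equivalent of the Grignard reagent deprotonates O6–H and the next adds once to the N-methoxy-N-methylamide, whose magnesium chelate survives until the cold acidic quench, so that neither over-addition nor migration of the new 1,1-disubstituted alkene into conjugation should occur and the hindered tert-butyl ester is left alone at −78 °C.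

Step 12
Reactants: 20 β-hydroxy ketone (4S,6S,7R)
Product: 21 6,8-anti-diol (4S,6S,7S,8R)
Conditions: Me4NBH(OAc)3, MeCN/AcOH (1:1), −30 °C
Reagents that add atoms: none
Why: Hydroxyl-directed Evans–Saksena reduction, in which the triacetoxyborohydride exchanges an acetate for O6 and delivers hydride intramolecularly through a chair-like six-membered transition state to give the 6,8-anti diol and thereby C8 (R), esters and alkenes being inert to this reagent.

Step 13
Reactants: 21 6,8-anti-diol (4S,6S,7S,8R)
Product: 22 lactone diene (4S,6S,7R,8R) with free 6-OH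
Conditions: CSA (20 mol%), CH2Cl2, 23 → 40 °C
Reagents that add atoms: none
Why: Acid-catalysed lactonisation (intramolecular transesterification with loss of tert-butanol), in which closure through the less hindered O8 gives the trans-4,5-disubstituted γ-lactone, favoured kinetically and thermodynamically over the cis lactone that the allylic O6 would form, the trans relationship of C7 and C8 following from centres already set.

Step 14
Reactants: 22 lactone diene (4S,6S,7R,8R)
Product: 23 bicyclic hydroxy lactone (4S,6S,7R,8R) with ring A trans-fused to ring B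
Conditions: RuCl2(=CH-C6H4-2-Oi-Pr)[1,3-bis(2-methylphenyl)imidazolidin-2-ylidene] (2 × 10 mol%), 1,4-benzoquinone (20 mol%), PhMe (2 mM), 80 °C, argon sparge
Reagents that add atoms: none
Why: The benzylidene ruthenium complex exchanges onto the less hindered C10 methylidene alkene, the resulting disubstituted alkylidene adds intramolecularly by [2+2] cycloaddition to the C5 methylidene alkene, and the ruthenacyclobutane cycloreverts to the C5=C10 double bond and a ruthenium methylidene, the two CH2 groups leaving as ethene. The closest known reaction type is ring-closing metathesis of two 1,1-disubstituted alkenes to tetrasubstituted cycloalkenes with second-generation Hoveyda–Grubbs catalysts whose carbene ligand carries small N-o-tolyl groups. Ring A closes as a six-membered carbocycle by joining C5 to C10 of a 1,7-diene, and it is trans-fused to ring B because the C7 and C8 arms already stand trans on the lactone. No stereocentre is formed, and C4, C6, C7 and C8 pass through unchanged. The step needs cyclisation to win over intermolecular metathesis and over ruthenium hydride isomerisation: the rigid trans-disubstituted lactone keeps the two alkenes close, the free O6 hydroxyl can hydrogen-bond to a chloride ligand and steer the alkylidene to the crowded C5 alkene, the C10 alkene with its CH2OPMB group is the only site open to initial loading, and high dilution, argon sparging and benzoquinone suppress dimers and alkene migration.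

Step 15
Reactants: 23 bicyclic hydroxy lactone (4S,6S,7R,8R)
Product: 24 6-O-TES ether of 23 (4S,6S,7S,8R)
Conditions: TESOTf, 2,6-lutidine, CH2Cl2, −78 → −40 °C
Reagents that add atoms: triethylsilyl trifluoromethanesulfonate, CC[Si](CC)(CC)OS(=O)(=O)C(F)(F)F
Why: Silylation of the hindered secondary allylic hydroxyl with the reactive silyl triflate removes the only acidic proton and blocks alkoxide-induced translactonisation before the lactone is enolised.

Step 16
Reactants: 24 6-O-TES ether (4S,6S,7S,8R)
Product: 27 α-methylidene lactone (4S,6S,7S,8R) with C11=C13H2, via Mannich base 25 (not isolated), via trimethylammonium iodide 26 (not isolated)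
Conditions: LiN(SiMe3)2, THF, −78 °C; CH2=NMe2+ I−, −78 → 23 °C; then MeI, CH2Cl2/MeOH, 23 °C; then aq NaHCO3, 23 °C
Reagents that add atoms: N,N-dimethylmethylideneammonium iodide, C=[N+](C)C.[I-]
Why: Eschenmoser methylenation, in which the lithium enolate of the lactone is aminomethylated at C11, the amine is quaternised and the ammonium salt undergoes base-induced β-elimination to the exocyclic alkene, the transient C11 centre being destroyed again and C7, β to the carbonyl, being unable to epimerise.

Step 17
Reactants: 27 α-methylidene lactone (4S,6S,7S,8R)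
Product: 28 diol (4S,6S,7R,8R) with free 1-OH and 6-OH
Conditions: HF·pyridine, pyridine, THF, 0 → 23 °C
Reagents that add atoms: none
Why: Fluoride-mediated desilylation under buffered non-basic conditions should remove both the secondary TES and the primary TBS ether without conjugate addition to the α-methylidene lactone or loss of the PMB ether.

Step 18
Reactants: 28 diol (4S,6S,7R,8R)
Product: 29 1,6-diacetate (4S,6S,7S,8R)
Conditions: Ac2O, pyridine, DMAP (10 mol%), CH2Cl2, 23 °C
Reagents that add atoms: acetic anhydride, CC(=O)OC(C)=O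
Why: DMAP-catalysed acetylation esterifies the primary O1 and the hindered secondary O6 hydroxyl in one operation and, by capping O6, excludes any later translactonisation.

Step 19
Reactants: 29 1,6-diacetate (4S,6S,7S,8R)
Product: 30 allylic alcohol (4S,6S,7S,8R) with free 14-OH
Conditions: DDQ, CH2Cl2/pH 7 phosphate buffer (10:1), 0 °C
Reagents that add atoms: none
Why: Oxidative cleavage of the 4-methoxybenzyl ether (hydride abstraction by the quinone and hydrolysis of the oxocarbenium ion) frees the primary allylic hydroxyl on C14, which stands trans to C6 across the ring alkene and so cannot take over the O6 acetate, while the acetates and the electron-poor methylidene lactone are inert.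

Step 20
Reactants: 30 allylic alcohol (4S,6S,7S,8R)
Product: 31 target compound (4S,6S,7S,8R)
Conditions: methacryloyl chloride, Et3N, DMAP (5 mol%), CH2Cl2, 0 °C
Reagents that add atoms: methacryloyl chloride, C=C(C)C(=O)Cl
Why: Acylation of the unhindered primary allylic alcohol with the acid chloride under nucleophilic catalysis completes the target, the low temperature and short reaction time keeping the two acrylate-type alkenes from polymerising.

Compound list
1 | (S)-citronellal, (3S)-3,7-dimethyloct-6-enal | C[C@@H](CCC=C(C)C)CC=O | starting material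
2 | (6S)-8,8-dimethoxy-2,6-dimethyloct-2-ene | C[C@@H](CCC=C(C)C)CC(OC)OC | intermediate
3 | ozonide of 2, 3-[(3S)-5,5-dimethoxy-3-methylpentyl]-5,5-dimethyl-1,2,4-trioxolane | C[C@@H](CCC1OOC(C)(C)O1)CC(OC)OC | intermediate
4 | (4S)-6,6-dimethoxy-4-methylhexan-1-ol | C[C@@H](CCCO)CC(OC)OC | intermediate
5 | tert-butyl{[(4S)-6,6-dimethoxy-4-methylhexyl]oxy}dimethylsilane | C[C@@H](CCCO[Si](C)(C)C(C)(C)C)CC(OC)OC | intermediate
6 | (3S)-6-[(tert-butyldimethylsilyl)oxy]-3-methylhexanal | C[C@@H](CCCO[Si](C)(C)C(C)(C)C)CC=O | intermediate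
7 | (3S)-6-[(tert-butyldimethylsilyl)oxy]-3-methyl-2-methylidenehexanal | C[C@@H](CCCO[Si](C)(C)C(C)(C)C)C(=C)C=O | intermediate
8 | 4-tert-butoxy-4-oxobutanoic acid (mono-tert-butyl succinate) | CC(C)(C)OC(=O)CCC(=O)O | starting material
9 | (4S)-4-benzyl-1,3-oxazolidin-2-one | O=C1N[C@@H](Cc2ccccc2)CO1 | starting material
10 | mixed anhydride of 8 with pivalic acid | CC(C)(C)OC(=O)CCC(=O)OC(=O)C(C)(C)C | intermediate
11 | tert-butyl 4-[(4S)-4-benzyl-2-oxo-1,3-oxazolidin-3-yl]-4-oxobutanoate | CC(C)(C)OC(=O)CCC(=O)N1[C@@H](Cc2ccccc2)COC1=O | intermediate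
12 | 2-methylidenepropane-1,3-diol | C=C(CO)CO | starting material
13 | 2-{[(4-methoxybenzyl)oxy]methyl}prop-2-en-1-ol | C=C(CO)COCc1ccc(OC)cc1 | intermediate
14 | 2-{[(4-methoxybenzyl)oxy]methyl}prop-2-en-1-yl methanesulfonate | C=C(COS(C)(=O)=O)COCc1ccc(OC)cc1 | intermediate
15 | 1-({[2-(chloromethyl)prop-2-en-1-yl]oxy}methyl)-4-methoxybenzene | C=C(CCl)COCc1ccc(OC)cc1 | intermediate
16 | 6-O-trimethylsilyl ether of 17 (4S,6S,7R) | CC(C)(C)OC(=O)C[C@@H](C(=O)N1[C@@H](Cc2ccccc2)COC1=O)[C@H](O[Si](C)(C)C)C(=C)[C@@H](C)CCCO[Si](C)(C)C(C)(C)C | intermediate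
17 | anti-aldol adduct (4S,6S,7R): C12 tert-butyl ester, C8 acyl-(S)-4-benzyl-oxazolidin-2-one, 6-OH, C5=CH2, 1-OTBS | CC(C)(C)OC(=O)C[C@@H](C(=O)N1[C@@H](Cc2ccccc2)COC1=O)[C@H](O)C(=C)[C@@H](C)CCCO[Si](C)(C)C(C)(C)C | intermediate
18 | Weinreb amide (4S,6S,7R): 17 with C8(=O)N(OMe)Me | CC(C)(C)OC(=O)C[C@@H](C(=O)N(C)OC)[C@H](O)C(=C)[C@@H](C)CCCO[Si](C)(C)C(C)(C)C | intermediate
19 | {2-[(4-methoxybenzyloxy)methyl]prop-2-en-1-yl}magnesium chloride | C=C(C[Mg]Cl)COCc1ccc(OC)cc1 | intermediate
20 | β-hydroxy ketone (4S,6S,7R): C8 ketone, C9H2–C10(=CH2)–C14H2–OPMB, 6-OH, C5=CH2, C12 tert-butyl ester, 1-OTBS | CC(C)(C)OC(=O)C[C@@H](C(=O)CC(=C)COCc1ccc(OC)cc1)[C@H](O)C(=C)[C@@H](C)CCCO[Si](C)(C)C(C)(C)C | intermediate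
21 | 6,8-anti-diol (4S,6S,7S,8R): 20 with C8H–OH | CC(C)(C)OC(=O)C[C@@H]([C@H](O)CC(=C)COCc1ccc(OC)cc1)[C@H](O)C(=C)[C@@H](C)CCCO[Si](C)(C)C(C)(C)C | intermediate
22 | lactone diene (4S,6S,7R,8R): trans-4,5-disubstituted γ-butyrolactone O8–C12, 6-OH, C5=CH2, C10=CH2, 14-OPMB, 1-OTBS | C=C(COCc1ccc(OC)cc1)C[C@H]1OC(=O)C[C@@H]1[C@H](O)C(=C)[C@@H](C)CCCO[Si](C)(C)C(C)(C)C | intermediate
23 | bicyclic hydroxy lactone (4S,6S,7R,8R): ring A (C5=C10) trans-fused to ring B, 6-OH, 14-OPMB, 1-OTBS | COc1ccc(COCC2=C([C@@H](C)CCCO[Si](C)(C)C(C)(C)C)[C@@H](O)[C@H]3CC(=O)O[C@@H]3C2)cc1 | intermediate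
24 | 6-O-TES ether of 23 (4S,6S,7S,8R) | COc1ccc(COCC2=C([C@@H](C)CCCO[Si](C)(C)C(C)(C)C)[C@@H](O[Si](CC)(CC)CC)[C@H]3CC(=O)O[C@@H]3C2)cc1 | intermediate
25 | Mannich base: 24 with CH2NMe2 on C11 (C11 epimers) | COc1ccc(COCC2=C([C@@H](C)CCCO[Si](C)(C)C(C)(C)C)[C@@H](O[Si](CC)(CC)CC)[C@H]3C(CN(C)C)C(=O)O[C@@H]3C2)cc1 | intermediate
26 | trimethylammonium iodide of 25 | COc1ccc(COCC2=C([C@@H](C)CCCO[Si](C)(C)C(C)(C)C)[C@@H](O[Si](CC)(CC)CC)[C@H]3C(C[N+](C)(C)C)C(=O)O[C@@H]3C2)cc1.[I-] | intermediate
27 | α-methylidene lactone (4S,6S,7S,8R): 24 with C11=C13H2 | COc1ccc(COCC2=C([C@@H](C)CCCO[Si](C)(C)C(C)(C)C)[C@@H](O[Si](CC)(CC)CC)[C@H]3C(=C)C(=O)O[C@@H]3C2)cc1 | intermediate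
28 | diol (4S,6S,7R,8R): 27 with free 1-OH and 6-OH | COc1ccc(COCC2=C([C@@H](C)CCCO)[C@@H](O)[C@H]3C(=C)C(=O)O[C@@H]3C2)cc1 | intermediate
29 | 1,6-diacetate of 28 (4S,6S,7S,8R) | COc1ccc(COCC2=C([C@@H](C)CCCOC(C)=O)[C@@H](OC(C)=O)[C@H]3C(=C)C(=O)O[C@@H]3C2)cc1 | intermediate
30 | allylic alcohol (4S,6S,7S,8R): 29 with free 14-OH | OCC1=C([C@@H](C)CCCOC(C)=O)[C@@H](OC(C)=O)[C@H]2C(=C)C(=O)O[C@@H]2C1 | intermediate
31 | target (4S,6S,7S,8R): 14-O-methacrylate of 30 | C=C(C)C(=O)OCC1=C([C@@H](C)CCCOC(C)=O)[C@@H](OC(C)=O)[C@H]2C(=C)C(=O)O[C@@H]2C1 | target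

Total step count: 20 (aldehyde 7 in 5 steps, imide 11 in 1 step, chloride 15 in 2 steps, then 12 steps).
Longest linear sequence: 17 steps (steps 1–5 and 9–20, from (S)-citronellal).

Steps most likely to fail, in order of risk

Step 14. The ruthenium alkylidene loaded at C10 may fail to engage the C5 alkene, which is branched on both sides. The catalyst would then decay, move the alkenes through ruthenium hydrides, isomerise the allylic alcohol to the ketone, or couple two molecules at the C10 alkene. The fallback sets out from 22. Silylation (TESOTf, 2,6-lutidine, CH2Cl2, −78 °C) gives the 6-O-TES lactone diene F1. Ring closure is then done with the hexavalent molybdenum imido alkylidene Mo(=CHCMe2Ph)(=N-2,6-i-Pr2C6H3)[OCMe(CF3)2]2 (20 mol%, benzene, 60 °C, inert atmosphere), which is more reactive towards crowded 1,1-disubstituted alkenes but needs every hydroxyl masked. This closure should give 24 directly, so the route is rejoined at 24 and step 15 is not needed.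

Step 11. The allylic Grignard reagent may also attack the tert-butyl ester, the magnesium alkoxide may trigger retro-aldol cleavage or enolisation, and the new 1,1-disubstituted alkene may move into conjugation with the ketone during work-up. The fallback sets out from 18 and builds C8 at the aldehyde oxidation level.
- Silylation (TESOTf, 2,6-lutidine) gives the 6-O-TES Weinreb amide F2, and i-Bu2AlH (THF, −78 °C) reduces it to the aldehyde F3.
- Chloride 15 is converted with n-Bu3SnLi (THF, −78 °C) into the allylstannane F4.
- F4 adds to F3 under BF3·OEt2 (CH2Cl2, −78 °C). Felkin–Anh and 1,3-anti induction reinforce each other for this anti α,β-disubstituted aldehyde, so the homoallylic alcohol F5 should have the C8 configuration of 21.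
- PPTS in MeOH (0 °C) removes the TES group and the route is rejoined at 21, replacing steps 11 and 12.

Step 13. Closure may take place through the allylic O6 hydroxyl to the cis lactone, or the acid may strip the primary silyl ether before lactonisation is complete. The fallback sets out from 20 and differentiates the two oxygens during the reduction. An Evans–Tishchenko reduction (SmI2 20 mol%, CH3CHO, THF, −10 °C) transfers hydride within the O6 hemiacetal and should give the anti diol 6-O-monoacetate F6, in which only O8–H is free. CSA (CH2Cl2, 23 °C) can then close only the wanted lactone, giving the 6-O-acetyl lactone diene F7. Brief methanolysis (K2CO3, MeOH, 0 °C) removes the acetate and the route is rejoined at 22.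

Further compounds
F1 | step 14 | 6-O-TES ether of lactone diene 22 (4S,6S,7S,8R) | C=C(COCc1ccc(OC)cc1)C[C@H]1OC(=O)C[C@@H]1[C@H](O[Si](CC)(CC)CC)C(=C)[C@@H](C)CCCO[Si](C)(C)C(C)(C)C
F2 | step 11 | 6-O-TES ether of Weinreb amide 18 (4S,6S,7R) | CC(C)(C)OC(=O)C[C@@H](C(=O)N(C)OC)[C@H](O[Si](CC)(CC)CC)C(=C)[C@@H](C)CCCO[Si](C)(C)C(C)(C)C
F3 | step 11 | C8 aldehyde (4S,6S,7R) with 6-OTES, C12 tert-butyl ester, 1-OTBS | CC(C)(C)OC(=O)C[C@@H](C=O)[C@H](O[Si](CC)(CC)CC)C(=C)[C@@H](C)CCCO[Si](C)(C)C(C)(C)C
F4 | step 11 | tributyl{2-[(4-methoxybenzyloxy)methyl]prop-2-en-1-yl}stannane | C=C(C[Sn](CCCC)(CCCC)CCCC)COCc1ccc(OC)cc1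
F5 | step 11 | 6-O-TES ether of diol 21 (4S,6S,7S,8R), free 8-OH | CC(C)(C)OC(=O)C[C@@H]([C@H](O)CC(=C)COCc1ccc(OC)cc1)[C@H](O[Si](CC)(CC)CC)C(=C)[C@@H](C)CCCO[Si](C)(C)C(C)(C)C
F6 | step 13 | 6-O-acetate of diol 21 (4S,6S,7S,8R), free 8-OH | CC(C)(C)OC(=O)C[C@@H]([C@H](O)CC(=C)COCc1ccc(OC)cc1)[C@H](OC(C)=O)C(=C)[C@@H](C)CCCO[Si](C)(C)C(C)(C)C
F7 | step 13 | 6-O-acetate of lactone diene 22 (4S,6S,7S,8R) | C=C(COCc1ccc(OC)cc1)C[C@H]1OC(=O)C[C@@H]1[C@H](OC(C)=O)C(=C)[C@@H](C)CCCO[Si](C)(C)C(C)(C)C
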